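(Readings and results come from a simulation for an exercise; scatter was added.)

If target is a way station on the road to its isomer, then the mixture carries a clock, and I would rather read that clock in powers of ten than follow each curve.

| setting | winter | midnight | noon | flask |
|---|---|---|---|---|
| substrate | 12 mM | 12 mM | 12 mM | 12 mM |
| partner | 0.60 equiv | 0.90 equiv | 1.2 equiv | 1.20 equiv |
| protic impurity | 3.6 mM | 3.6 mM | 1.8 mM | 3.60 mM |
| free catalyst | 0.5 mol% | 0.5 mol% | 0.5 mol% | 0.5 mol% |
| second catalyst | 0.5 mol% | 0.5 mol% | 0.5 mol% | 0.5 mol% |
| remark | run made earlier | run made earlier | run made earlier |  |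
| time |  |  |  | 8.0 min |

| run | time / min | isomer of the product / % | target / % |
|---|---|---|---|
| winter | 1.00 | 8.9 | 28.0 |
| winter | 2.00 | 17.0 | 23.5 |
| winter | 3.00 | 25.8 | 14.8 |
| winter | 4.00 | 27.9 | 10.9 |
| winter | 5.00 | 30.3 | 6.8 |
| midnight | 0.417 | 4.0 | 40.4 |
| midnight | 0.667 | 6.3 | 42.2 |
| midnight | 1.33 | 19.3 | 40.5 |
| midnight | 2.50 | 32.2 | 29.8 |
| midnight | 5.00 | 49.0 | 12.0 |
| noon | 0.417 | 4.5 | 51.1 |
| noon | 0.667 | 10.7 | 58.3 |
| noon | 1.33 | 25.0 | 57.6 |
| noon | 2.50 | 43.7 | 43.9 |
| noon | 5.00 | 72.3 | 21.6 |

(scatter of a reading: 1 percentage point)

- ratio of isomer of the product to target at 2.0 s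
- ratio of isomer of the product to target at 8.0 min
- which of isomer of the product and target there is more of at 8.0 min



I define the clock rate as the rise per minute of the logarithm to base ten of c(isomer of the product) plus c(target), taken over c(target). While that sum holds steady, a fixed clock rate means a first-order loss of target. In the midnight run the sum of the two has stopped growing, 62.0 % at 2.50 min and 61.0 % at 5.00 min, so I read the clock there, and in powers of ten it gives 0.155 min⁻¹. The winter run, with 0.60 equiv of partner, reads 0.149 min⁻¹ between 3.00 min and 5.00 min, so between these two partner charges, at the same protic impurity, I see no clear change in the clock.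

Multiplied by 2.3, the clock rate becomes a pseudo-first-order constant for the loss of target, 0.357 min⁻¹. Target made at a steady pace in the first moments has an average age of the elapsed time over two, so at 2.0 s I expect a ratio near 0.00595.

For the end I start from the midnight position at 5.00 min and run the clock for the remaining 3.00 min, which gives a ratio of 13.8. The start is the weak link: the flask has the noon partner charge, 1.20 equiv, but the midnight protic impurity, 3.60 mM against 1.8 mM in the noon run, and the noon sum still climbs from 87.6 % to 93.9 %, which I read as young target still entering. Keeping that difference in impurity in mind, I start from the noon reading with the noon clock, slower at 0.135 min⁻¹, and commit to 10.1, with isomer ahead.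

The forecast gives 0.006, 10 and isomer of the product: “Isomer/target is about 10, so isomer leads.” The flask gives 0.00645 at 2.0 s and 7.18 at 8.0 min, with 78.5 % isomer of the product against 10.9 % target.

    substrate + free catalyst ⇌ free catalyst + intermediate (K = 0.402, k = 3960 M⁻¹ s⁻¹)
    target + free catalyst ⇌ isomer of the product + free catalyst, rate k2*[free catalyst]*[target] forward; the back reaction follows from the equilibrium constant (K = 15.5, k = 149 M⁻¹ s⁻¹)
    partner + protic impurity → quenched reagent (k = 8.82 M⁻¹ s⁻¹)
    partner + second catalyst + intermediate → second catalyst + target (k = 2.58 × 10⁵ M⁻² s⁻¹)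
    2 free catalyst ⇌ resting dimer (K = 5300 M⁻¹, k = 571 M⁻¹ s⁻¹)

In the flask the forward half-life of target by its isomerisation, 1.8 min at 0.159 min, is short against the 8.0 min of the run, and at 8.0 min target is made at 0.114 of the rate at which it is used up, each step taken net. Taken on the flask from 4.00 min to 8.0 min, the clock rate is 0.103 min⁻¹, against the 0.155 min⁻¹ read in the midnight run, and averaged from the start to 8.0 min it is 0.122 min⁻¹ in the neighbour flask with 2 mol% of second catalyst, whose ratio stands at 8.52.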